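Locants used throughout: unit A = lactone C1(=O), O2, C3 (bearing the Z-butylidene carbon C8) and ring A C3a–C4–C5–C6–C7–C7a; unit B = lactone C1'(=O), O2', spiro C3', benzo ring C3a'–C7a', propyl-bearing C8'. The cyclobutane is C6–C7–C3'–C8'.

## The problem

Compound 9 joins a 6,7-dihydro-Z-ligustilide unit (ring A with a tetrasubstituted C3a=C7a bond and a Z-butylidene butenolide) through C6 and C7 to a 3-propylphthalide unit, so that C6–C7–C3'–C8' is a cyclobutane cis-fused to ring A and spiro-linked at C3' to the phthalide. All four stereocentres (6S, 7R, 3'R, 8'R) lie on this ring: H-6, H-7 and H-8' share the convex face, the propyl group lies on the concave face under ring A, and at quaternary C3' the aryl carbon is convex and O2' concave. The obvious building blocks carry no stereocentre, so the absolute configuration has to come from a catalyst, after which C6 can dictate C7 through the ring fusion and the folded bicyclo[4.2.0] core can dictate C3'. The concave propyl is the less stable orientation and is α to the carbonyl in any cyclobutanone precursor, so it must be set kinetically and kept away from base. The Z-alkylidene butenolide is an enol lactone that opens with amines, alkoxides and hard organometallics and isomerises or aromatises with light, acid or air, and the strained ring with its tertiary benzylic C–O bond will not tolerate strong acid. Adding a ketene across C6=C7 of the ring-A diene of 1 would put the carbonyl carbon on the diene terminus C6, not on C7, so the four-membered ring needs another origin. That origin is offered by the position of the oxidised carbon C3' on C7, one allyl terminus away from C3a across C3a=C7a: returning C3' to C3a, with the double bond moving to C7a=C7, turns the cyclobutanone into a bicyclo[2.2.2]oct-5-en-2-one with bridgeheads C3a and C6, which is a Diels–Alder adduct of the ring-A diene of 1.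

## Retrosynthesis

**9 to 5 and 6.** The bonds C3'–C3a' and O2'–C1' are cut. This removes the phthalide as the ortho-magnesiated benzoate 7, made from iodide 6, and leaves cyclobutanone 5. The cut is preferred to opening the cyclobutane first, because it takes away seven carbons, two rings and the quaternary stereocentre in one operation and leaves a ketone as the handle for the ring-forming step. Compound 5 has three stereocentres and no aryl group. The forward reaction must add to the convex face, choose the strained ketone over the conjugated enol lactone, avoid enolisation towards C8' and C7, and lactonise through alkoxide 8 in the same flask.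

**5 to 4 (key disconnection).** In 5 the bond C7–C3' is broken and C3a–C3' is formed, with the alkene moved from C3a=C7a to C7a=C7; this gives bicyclo[2.2.2]octenone 4. The neighbouring cut, a [2+2] cycloaddition of a ketene to C6=C7 of 1, is shorter but would deliver the regioisomer with the carbonyl on C6. Compound 4 is an isomer of 5 and no lighter, but it exchanges a four-membered-ring problem for a six-membered cycloadduct whose relative configuration follows the endo rule. The forward step is a photochemical 1,3-acyl shift, which has to proceed through the singlet state, stop before the product is photolysed, and leave C6 and C8' untouched.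

**4 to 3.** The ketone at C3' of 4 is traced back to the formyl-bearing carbon of aldehyde 3 (one C–C bond to a CHO group added). A β-alkyl ketene equivalent that is both a good dienophile and open to asymmetric catalysis is not at hand, whereas an enal is; the formyl carbon is then excised oxidatively. The forward reaction must convert CH–CHO into C=O without nucleophilic amines or strong base, so that the enol lactone and the epimerisable C8' survive.

**3 to 1 and 2.** The bonds C3a–C3' and C6–C8' of 3 are cut in a Diels–Alder sense, giving Z-ligustilide 1 as diene and (E)-hex-2-enal 2 as dienophile. Both are bought; 1 already contains ring A, the lactone and the Z-butylidene group, and 2 brings C3', C8' and the propyl chain. The forward reaction must join C8' to C6 (not to C3a), proceed endo so that the propyl group ends over the C4–C5 bridge, and take place on one face of the enal under catalyst control.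

## Roads not taken

**Alternative 1:** Ring A is cut at C5–C6 and C7–C7a, so the four-membered ring is bought and the six-membered ring is made. The dienophile is cyclobut-2-enone A1 and the diene is (E)-1-(triisopropylsilyloxy)buta-1,3-diene A2. Under a chiral oxazaborolidine activated by AlBr3, A1 would add A2 to give the cis-fused silyloxy-bicyclo[4.2.0]octenone A3.
- Merits: A1 is an unusually reactive dienophile, A2 is a simple electron-rich partner, and the catalytic reaction sets C6, C7 and the absolute configuration at once. The ketone arrives on C7 with no regiochemical question and no photochemistry. In these respects it is better precedented than the chosen key step.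
- Weak points: A3 lacks the propyl group. Alkylation of its enolate would enter from the convex face and give the wrong C8' epimer unless a kinetic protonation follows. A3 also lacks the whole butenolide: C1 on C7a, C3 with the butylidene chain on C3a, and the tetrasubstituted C3a=C7a bond would all have to be built from a silyl ether and a C3a=C4 alkene beside a sensitive cyclobutanone. A1 is volatile, polymerises and must itself be prepared.
- Comparison: the chosen plan offers four steps, a unit A that is bought intact, and a propyl configuration that follows from the endo rule. Against this it accepts a less certain photochemical step.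

**Alternative 2:** The phthalide is cut into three pieces (C3'–C3a', C3'–O2' and C1'–C7a'). The three components are 2-(trimethylsilyl)phenyl trifluoromethanesulfonate A4 as aryne source, tert-butyl isocyanide A5 and cis-8-propylbicyclo[4.2.0]oct-2-en-7-one A6. With CsF, the aryne set free from A4 would take up A5 at one carbon and the carbonyl group of A6 at the other to give the spiro iminolactone A7, whose C=N bond must then be hydrolysed.
- Merits: no low-temperature organometallic reagent is needed, the medium is close to neutral, and attack on the convex face of A6 should be as selective as in the chosen last step.
- Weak points: such couplings run best with aldehydes and activated ketones. A hindered, enolisable cyclobutanone such as A6 is a poor and acidic partner for the aryl anion formed from A4 and A5, which risks proton transfer and loss of C8'. A hydrolysis step is added after A7. The plan also leaves open how the cyclobutanone is made, and A6 carries only a C4=C5 alkene where unit A has its lactone.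
- Comparison: this is a different last step rather than a different route. The aryl Grignard reagent of the chosen plan delivers C1' at the lactone oxidation level in one operation; the aryne coupling remains a possible substitute if basicity proves limiting.

**Alternative 3:** The cyclobutane is cut at C3'–C8' and the lactone at O2'–C1'. SmI2 would couple the two ketones of the cis-1,4-diketone A8 (butanoyl on C6, 2-(methoxycarbonyl)benzoyl on C7), and the C3' alkoxide would lactonise onto the ester to give the spiro-phthalide cyclobutanol A9.
- Merits: the ring and the spiro-lactone form in one reductive step with chelation control. The two most hindered carbons are joined directly, with no photochemistry and no regiochemical issue. For the C3' stereocentre it is at least as good as the chosen plan.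
- Weak points: in A9, C8' emerges as a tertiary alcohol with propyl convex. A radical deoxygenation is therefore needed, and its hydrogen delivery becomes a new stereo-determining event. The cis-diacyl arrangement of A8 epimerises easily, and the aryl ketone or the ester can be reduced alone. Unit A is again only a silyl ether on a cyclohexane.
- Comparison: the chosen plan needs no deoxygenation and carries the lactone from the start. Against this, its ring-forming step is contra-thermodynamic and light-driven.

Key step: step 3

Assumption: Z-ligustilide 1 is purchased as the isolated natural product and chromatographed immediately before use, since it oxidises and dimerises on storage; both enantiomers of the imidazolidinone catalyst are commercial.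

**Step 1**
Reactants: 1 Z-ligustilide; 2 (E)-hex-2-enal
Product: 3 endo Diels–Alder aldehyde (3aS,6S,3'S,8'R)
Conditions: 2 (3 equiv), (5R)-5-benzyl-2,2,3-trimethylimidazolidin-4-one·HCl (20 mol%), MeCN/H2O (95:5), rt, Ar, dark
Reagents that add atoms: none
Why: Iminium-ion-catalysed Diels–Alder reaction of an enal with a cyclic 1,3-diene; the ring-A diene C6=C7–C7a=C3a is the only s-cis diene of 1, and its larger HOMO coefficient and smaller steric demand lie at C6 (a terminus of the C6-to-C8 triene), so the electrophilic propyl-bearing β-carbon (C8') should bond to C6 and the α-carbon (C3') to C3a. The endo transition state places the formyl group under C7=C7a and the propyl group over the C4–C5 bridge, and the (5R)-benzyl group shields one face of the E-iminium ion so that C8' is formed R, which together with endo addition fixes C6 and C3a; C3' is erased in step 2.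

**Step 2**
Reactants: 3 endo Diels–Alder aldehyde
Product: 4 bicyclo[2.2.2]octenone (3aS,6R,8'R)
Conditions: Cu(OAc)2 (20 mol%), 2,2'-bipyridine (20 mol%), DABCO (1 equiv), O2 (1 atm), DMF, 40 °C
Reagents that add atoms: dioxygen, O=O
Why: Cu(OAc)2-catalysed aerobic deformylation of an α-branched aldehyde: the enol of 3 is oxygenated at C3' by O2 under divalent copper and the α-hydroperoxy aldehyde fragments to the ketone and formic acid. DABCO is a tertiary amine that cannot open the enol lactone, the electron-poor C7=C7a and enol-ester C3=C8 bonds are not oxygenated, and under these mild conditions the ketone should not enolise, so C8' is kept.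

**Step 3**
Reactants: 4 bicyclo[2.2.2]octenone
Product: 5 cis-fused cyclobutanone (6S,7R,8'R)
Conditions: hν (310 nm), degassed PhH (0.01 M), rt, FEP flow reactor, partial conversion, 4 recycled
Reagents that add atoms: none
Why: Photochemical 1,3-acyl shift of a β,γ-unsaturated ketone, the known singlet reaction by which bicyclo[2.2.2]oct-5-en-2-ones give bicyclo[4.2.0]oct-2-en-7-ones. Excitation of the ketone n→π* band, where the enoate and enol-ester chromophores of 4 are transparent, is followed by Norrish α-cleavage of C3'–C3a, the weaker α-bond because it releases a tertiary radical delocalised over C3a–C7a–C7. The acyl radical stays tethered through C8'–C6 and recombines at C7, which forms C7–C3', closes the cyclobutanone by radical-pair recombination (a suprafacial 1,3-shift) and returns the alkene to C3a=C7a in conjugation with the lactone and the butylidene group. The new stereocentre C7 is set by C6, since the two-atom tether can reach only the face of C7 on which C8' already sits, so the ring fusion must be cis. C6 and C8' take no part in bond breaking, so the propyl group of 4, syn to the C4–C5 bridge, becomes the concave propyl of 5. The step needs the singlet 1,3-shift to win over triplet oxa-di-π-methane rearrangement, decarbonylation and cycloreversion to a ketene; direct irradiation without sensitiser and the fully substituted allylic bridgehead, which makes α-cleavage fast, are meant to secure this. Because 5 absorbs more strongly than 4 and is itself a β,γ-unsaturated cyclobutanone, the solution is passed through a thin-film flow reactor to partial conversion and 4 is recycled.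

**Step 4**
Reactants: 5 cis-fused cyclobutanone; 6 propan-2-yl 2-iodobenzoate
Product: 9 target spiro-phthalide (6S,7R,3'R,8'R), via arylmagnesium chloride 7 (not isolated), via chloromagnesium alkoxide 8 (not isolated)
Conditions: 6, iPrMgCl·LiCl, THF, −40 °C; then 5, LaCl3·2LiCl (30 mol%), THF, −40 → 0 °C, then rt; aq. NH4Cl
Reagents that add atoms: none
Why: Iodine–magnesium exchange gives the ester-bearing aryl Grignard reagent 7, which adds 1,2 to the strained cyclobutanone carbonyl (more electrophilic than the conjugated enol lactone) while LaCl3·2LiCl suppresses enolisation at C8' and C7; alkoxide 8 then displaces isopropoxide from the ortho ester to close the phthalide. C3' is set by attack on the convex face of the cis-fused bicyclo[4.2.0]octanone, anti to ring A and to the concave propyl group, which places the aryl carbon convex and O2' concave as in 9.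

## Compound list

1 | Z-ligustilide, (3Z)-3-butylidene-4,5-dihydro-2-benzofuran-1(3H)-one | CCC/C=C1\OC(=O)C2=C1CCC=C2 | starting material
2 | (E)-hex-2-enal | CCC/C=C/C=O | starting material
3 | endo Diels–Alder aldehyde (3aS,6S,3'S,8'R): Z-3-butylidene γ-lactone (C1, O2, C3) fused at C3a–C7a to a bicyclo[2.2.2]octene with bridgeheads C3a (quaternary) and C6 (H) and bridges C7a=C7, C4–C5 and C3'–C8'; CHO on C3' syn to the C7=C7a bridge, n-propyl on C8' syn to the C4–C5 bridge, trans to CHO | CCC/C=C1\OC(=O)C2=C[C@H]3CC[C@@]12[C@@H](C=O)[C@@H]3CCC | intermediate
4 | bicyclo[2.2.2]octenone (3aS,6R,8'R): as 3 but with C3' a ketone between C3a and C8'; n-propyl on C8' syn to the C4–C5 bridge, H-8' syn to C7=C7a | CCC/C=C1\OC(=O)C2=C[C@H]3CC[C@@]12C(=O)[C@@H]3CCC | intermediate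
5 | cis-fused cyclobutanone (6S,7R,8'R): Z-3-butylidene-4,5,6,7-tetrahydrophthalide (C3a=C7a) with the cyclobutanone C6–C7–C3'(=O)–C8' fused at C6–C7; H-6, H-7 and H-8' on the convex face, n-propyl on C8' on the concave face, cis to C5 and C7a | CCC/C=C1\OC(=O)C2=C1CC[C@H]1[C@@H](CCC)C(=O)[C@@H]21 | intermediate
6 | propan-2-yl 2-iodobenzoate | CC(C)OC(=O)c1ccccc1I | starting material
7 | [2-(propan-2-yloxycarbonyl)phenyl]magnesium chloride, LiCl complex | CC(C)OC(=O)c1ccccc1[Mg]Cl | intermediate
8 | chloromagnesium alkoxide of the tertiary cyclobutanol: 5 with C3' bearing O–MgCl (concave) and the 2-(propan-2-yloxycarbonyl)phenyl group (convex) | CCC/C=C1\OC(=O)C2=C1CC[C@H]1[C@@H](CCC)[C@](O[Mg]Cl)(c3ccccc3C(=O)OC(C)C)[C@@H]21 | intermediate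
9 | target (6S,7R,3'R,8'R): Z-3-butylidene-4,5,6,7-tetrahydrophthalide cis-fused at C6–C7 to a cyclobutane whose C3' is the spiro C3 of a phthalide (aryl convex, O2' concave) and whose C8' carries n-propyl on the concave face | CCC/C=C1\OC(=O)C2=C1CC[C@H]1[C@@H](CCC)[C@@]3(OC(=O)c4ccccc43)[C@@H]21 | target

## Step count and least certain steps

Total step count: 4. Longest linear sequence: 4 steps (1 → 3 → 4 → 5 → 9).

**Step 3 (key step).** Three processes are most likely to defeat the step. The first is fragmentation of the acyl/allyl radical pair, or of the excited product, by cycloreversion to a ketene and the conjugated triene; this is favoured because the triene is stable and the product absorbs more strongly than the substrate. The second is leakage into the triplet manifold (oxa-di-π-methane rearrangement, decarbonylation), helped by the enoate on the migrating alkene. The third is photoisomerisation of the butylidene double bond, which would be re-equilibrated to Z with catalytic I2.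

Fallback: the cyclobutane is made by a different bond set, setting out from 1 and returning at 9. Compound 1 and commercial (Z)-3-butylidenephthalide (CCC/C=C1\OC(=O)c2ccccc12) would be irradiated together under triplet sensitisation (thioxanthone, 385–405 nm) in a crossed [2+2] photocycloaddition of C6=C7 with the exocyclic C3'=C8' bond. The more stabilised 1,4-biradical (C6–C8' formed first, leaving a pentadienyl radical over C7/C3a/C8 and a benzylic α-oxy radical at C3') leads to the required 6–8'/7–3' connectivity. The adduct is racemic, so 9 would be formed together with the enantiomer of the target F1, besides diastereomers and homodimers, and 9 would be separated on a chiral stationary phase. The price is loss of catalytic control over absolute and relative configuration.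

**Step 1.** The hindered, weakly nucleophilic diene may react too slowly with the β-propyl iminium ion, so that acid-promoted dimerisation or aromatisation of 1 takes over; endo/exo selectivity may also erode, and the exo adduct cannot be corrected later.

Fallback: the propyl group is introduced after the cycloaddition, setting out from 1 and returning at 4. Compound 1 and acrolein, the most reactive partner for cyclohexadienes in this catalysis, with the same (5R) catalyst should give the nor-propyl endo aldehyde F2. The Cu(OAc)2/O2 deformylation of step 2 should then give the nor-propyl ketone F3, which can enolise only towards C8'. LDA and 1-iodopropane/DMPU at −78 °C should alkylate from the less hindered alkene side to give the C8' epimer of 4 F4 (propyl syn to C7=C7a). Deprotonation of this epimer with LDA and kinetic protonation from the same alkene side by a bulky phenol should place H syn to the alkene and the propyl group over the C4–C5 bridge, which is 4. The same deprotonation and kinetic protonation would also repair 4 if C8' is partly epimerised in step 2.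

**Step 2.** Enolisation of the product ketone by the amine base at C8' would erode the kinetic propyl configuration, and the base or the copper salt may attack the enol lactone.

Fallback (from 3, returning at 4): TBSOTf/Et3N in CH2Cl2 should give the silyl enol ether F5. Ozone (1 equiv, CH2Cl2, pyridine, −78 °C; Me2S) should then cleave this most electron-rich alkene selectively to 4 under non-basic conditions.

**Step 4.** The ester-bearing Grignard reagent is a sluggish nucleophile. Deprotonation at C7 or C8' may compete (scrambling C8'), as may attack on the dienyl lactone, incomplete ring closure of the hindered alkoxide, or strain-driven opening of the cyclobutanolate.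

Fallback (from 5, returning at 9): a more nucleophilic ester-free aryl donor is used and the lactone carbonyl is made by oxidation. Commercial tert-butyl[(2-bromophenyl)methoxy]dimethylsilane (CC(C)(C)[Si](C)(C)OCc1ccccc1Br) and Mg turnings in THF give the Grignard reagent F6. Its addition to 5 with LaCl3·2LiCl at −78 °C should give, again from the convex face, the silyl-protected carbinol F7. HF·pyridine in THF then removes the silyl group to give the diol F8, and TEMPO/PhI(OAc)2 oxidises the benzylic primary alcohol through the lactol to the phthalide 9.

## Further compounds

F1 | step 3 | enantiomer of the target (6R,7S,3'S,8'S), formed with 9 in the racemic photocycloaddition | CCC/C=C1\OC(=O)C2=C1CC[C@@H]1[C@H](CCC)[C@]3(OC(=O)c4ccccc43)[C@H]21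
F2 | step 1 | nor-propyl endo aldehyde: as 3 with C8' = CH2, CHO on C3' syn to C7=C7a | CCC/C=C1\OC(=O)C2=C[C@H]3CC[C@@]12[C@@H](C=O)C3
F3 | step 1 | nor-propyl bicyclo[2.2.2]octenone: as 4 with C8' = CH2 | CCC/C=C1\OC(=O)C2=C[C@H]3CC[C@@]12C(=O)C3
F4 | step 1 | C8' epimer of 4, n-propyl syn to the C7=C7a bridge | CCC/C=C1\OC(=O)C2=C[C@H]3CC[C@@]12C(=O)[C@H]3CCC
F5 | step 2 | tert-butyldimethylsilyl enol ether of 3 (C3'=CH–OSi, either geometry) | CCC/C=C1\OC(=O)C2=C[C@H]3CC[C@@]12C(=CO[Si](C)(C)C(C)(C)C)[C@@H]3CCC
F6 | step 4 | [2-({[tert-butyl(dimethyl)silyl]oxy}methyl)phenyl]magnesium bromide | CC(C)(C)[Si](C)(C)OCc1ccccc1[Mg]Br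
F7 | step 4 | tertiary cyclobutanol from 5: C3' bearing OH (concave) and the 2-(silyloxymethyl)phenyl group (convex) | CCC/C=C1\OC(=O)C2=C1CC[C@H]1[C@@H](CCC)[C@](O)(c3ccccc3CO[Si](C)(C)C(C)(C)C)[C@@H]21
F8 | step 4 | diol: as F7 with free CH2OH | CCC/C=C1\OC(=O)C2=C1CC[C@H]1[C@@H](CCC)[C@](O)(c3ccccc3CO)[C@@H]21
A1 | alternative 1 | cyclobut-2-enone | O=C1CC=C1
A2 | alternative 1 | (E)-1-(triisopropylsilyloxy)buta-1,3-diene | C=C/C=C/O[Si](C(C)C)(C(C)C)C(C)C
A3 | alternative 1 | cis-2-(triisopropylsilyloxy)bicyclo[4.2.0]oct-3-en-8-one | CC(C)[Si](O[C@H]1C=CC[C@H]2CC(=O)[C@@H]12)(C(C)C)C(C)C
A4 | alternative 2 | 2-(trimethylsilyl)phenyl trifluoromethanesulfonate | C[Si](C)(C)c1ccccc1OS(=O)(=O)C(F)(F)F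
A5 | alternative 2 | tert-butyl isocyanide | CC(C)(C)[N+]#[C-]
A6 | alternative 2 | cis-8-propylbicyclo[4.2.0]oct-2-en-7-one, propyl concave | C1CC=C[C@H]2[C@@H](CCC)C(=O)[C@@H]12
A7 | alternative 2 | spiro N-tert-butyl iminoisobenzofuran on the propyl-bicyclo[4.2.0]octene | C1CC=C[C@H]2[C@@H](CCC)[C@@]3(OC(=NC(C)(C)C)c4ccccc43)[C@@H]12
A8 | alternative 3 | cis-1,4-diketone: silyloxycyclohexane with butanoyl on C6 and 2-(methoxycarbonyl)benzoyl on C7 | C1[C@@H](O[Si](C)(C)C(C)(C)C)CC[C@@H](C(=O)CCC)[C@H]1C(=O)c1ccccc1C(=O)OC
A9 | alternative 3 | spiro-phthalide cyclobutanol, C8' hydroxyl concave and propyl convex | C1[C@@H](O[Si](C)(C)C(C)(C)C)CC[C@H]2[C@](O)(CCC)[C@@]3(OC(=O)c4ccccc43)[C@@H]12
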